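**Retrosynthetic overview**

1. The last disconnection removes two benzyl ethers (enol O at C3 of the butenolide and the phenol of the 4-hydroxyphenyl ring D). The protected butenolide (ring A: O1, C2(=O), C3, C4, C5) is then cut in one operation at the lactone O1–C5 bond and at the C4–aryl bond.
2. Enabling feature: C2–C3–C4–C5 of ring A is an unbranched four-carbon chain in which C4 carries only the aryl group and C5 is fully substituted (CO2Me, CH2Ar). This is the skeleton of a tetrasubstituted 2,3-allenoic acid, HO2C–C(OBn)=C=C(CO2Me)CH2Ar: the central allene carbon takes the aryl group from palladium, the acid oxygen closes onto the ester-bearing terminus, and the allene axis becomes the quaternary stereocentre.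
3. The allene axis is set by asymmetric phase-transfer benzylation of a trisubstituted benzyloxyallene diester (from methyl propiolate and tert-butyl glyoxylate) with a chromanylmethyl bromide.
4. The chroman carbinol stereocentre comes from Jacobsen–Katsuki epoxidation of a 2,2-dimethylchromene and hydride opening at C4.
5. Ring order: the pyran ring C is fused onto the benzoate ring B first (Claisen/electrocyclization); butenolide ring A is closed last, with ring D attached in the same step.

Key step: step 12

Assumption (remark on the chemistry): the sense of induction of the chiral catalysts in steps 3 and 10 is assigned by analogy with closely related substrates; the antipodal catalyst would be used if the opposite sense were found.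

**Route**

Step 1
Reactants: 1 methyl 4-hydroxybenzoate; 2 3-chloro-3-methylbut-1-yne
Product: 3 methyl 4-[(2-methylbut-3-yn-2-yl)oxy]benzoate
Conditions: DBU, CuCl2·2H2O (cat.), MeCN, 0 °C
Reagents that add atoms: none
Why: copper-catalysed O-propargylation of a phenol with a tertiary propargylic chloride should give the aryl 1,1-dimethylpropargyl ether cleanly, also with an electron-poor phenol.

Step 2
Reactants: 3 methyl 4-[(2-methylbut-3-yn-2-yl)oxy]benzoate
Product: 5 methyl 2,2-dimethyl-2H-chromene-6-carboxylate, via ortho-allenylphenol 4 (not isolated)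
Conditions: N,N-diethylaniline, 190 °C
Reagents that add atoms: none
Why: aromatic propargyl Claisen rearrangement to the ortho-allenylphenol, 1,5-hydrogen shift to the ortho-quinone methide and oxa-6π electrocyclization should close the pyran ring, with the ester ending up at C6.

Step 3
Reactants: 5 methyl 2,2-dimethyl-2H-chromene-6-carboxylate
Product: 6 methyl (3R,4R)-3,4-epoxy-2,2-dimethyl-3,4-dihydro-2H-chromene-6-carboxylate
Conditions: (R,R)-N,N'-bis(3,5-di-tert-butylsalicylidene)-1,2-cyclohexanediaminomanganese chloride [(R,R)-(salen)MnCl] (cat.), aq. NaOCl (pH 11.3 buffer), 4-phenylpyridine N-oxide (cat.), CH2Cl2, 0 °C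
Reagents that add atoms: sodium hypochlorite, [Na+].[O-]Cl
Why: Jacobsen–Katsuki epoxidation, for which 6-acceptor-substituted 2,2-dimethylchromenes are the archetypal substrates; the (R,R)-configured trivalent manganese salen complex is expected to deliver oxygen to the face that gives the (3R,4R)-epoxide, which fixes C3 of the chroman.

Step 4
Reactants: 6 methyl (3R,4R)-3,4-epoxy-2,2-dimethyl-3,4-dihydro-2H-chromene-6-carboxylate
Product: 7 (3R)-6-(hydroxymethyl)-2,2-dimethyl-3,4-dihydro-2H-chromen-3-ol
Conditions: LiAlH4, THF, 0 °C to rt; aq. NaOH work-up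
Reagents that add atoms: none
Why: hydride reduction of the ester together with SN2 opening of the epoxide at the benzylic, less hindered C4 (C3 is shielded by the quaternary C2) should leave the C3–O bond and its (R) configuration untouched.

Step 5
Reactants: 7 (3R)-6-(hydroxymethyl)-2,2-dimethyl-3,4-dihydro-2H-chromen-3-ol
Product: 8 (3R)-6-(bromomethyl)-2,2-dimethyl-3,4-dihydro-2H-chromen-3-ol
Conditions: 48% aq. HBr, toluene, 0 °C to rt; used crude at once
Reagents that add atoms: hydrogen bromide, Br
Why: SN1 substitution selective for the para-alkoxybenzylic alcohol, which ionizes readily, whereas the hindered secondary alcohol next to the quaternary carbon cannot ionize and should remain.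

Step 6
Reactants: 9 di-tert-butyl L-tartrate
Product: 10 tert-butyl glyoxylate
Conditions: H5IO6, Et2O, rt; then distillation
Reagents that add atoms: none
Why: periodic acid glycol cleavage (Malaprade reaction) of the tartrate diol should give two equivalents of the glyoxylate.

Step 7
Reactants: 11 methyl propiolate; 10 tert-butyl glyoxylate
Product: 13 racemic 1-tert-butyl 5-methyl 2-hydroxypent-3-ynedioate, via methyl 3-lithiopropiolate 12 (not isolated)
Conditions: LiN(SiMe3)2, THF, −78 °C; then 10, −78 °C; AcOH quench at −78 °C
Reagents that add atoms: none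
Why: 1,2-addition of a lithium acetylide to an aldehyde; the cold acidic quench should prevent base-induced isomerization of the γ-hydroxy alkynoate.

Step 8
Reactants: 13 racemic 1-tert-butyl 5-methyl 2-hydroxypent-3-ynedioate
Product: 14 racemic 1-tert-butyl 5-methyl 2-(benzyloxy)pent-3-ynedioate
Conditions: BnOC(=NH)CCl3, TfOH (cat.), CH2Cl2/cyclohexane, 0 °C
Reagents that add atoms: benzyl 2,2,2-trichloroacetimidate, N=C(OCc1ccccc1)C(Cl)(Cl)Cl
Why: acid-catalysed O-benzylation with a trichloroacetimidate, chosen because basic benzylation would isomerize the hydroxy alkynoate to an oxo-enoate.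

Step 9
Reactants: 14 racemic 1-tert-butyl 5-methyl 2-(benzyloxy)pent-3-ynedioate
Product: 15 racemic 1-tert-butyl 5-methyl 2-(benzyloxy)penta-2,3-dienedioate
Conditions: Et3N (cat.), CH2Cl2, 0 °C to rt; used without storage
Reagents that add atoms: none
Why: base-catalysed propargyl-to-allenyl prototropic isomerization, which should be driven by conjugation of the allene with both esters and the benzyloxy donor.

Step 10
Reactants: 15 racemic 1-tert-butyl 5-methyl 2-(benzyloxy)penta-2,3-dienedioate; 8 (3R)-6-(bromomethyl)-2,2-dimethyl-3,4-dihydro-2H-chromen-3-ol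
Product: 16 1-tert-butyl 5-methyl (Ra)-2-(benzyloxy)-4-{[(3R)-3-hydroxy-2,2-dimethyl-3,4-dihydro-2H-chromen-6-yl]methyl}penta-2,3-dienedioate
Conditions: chiral C2-symmetric N-spiro bis(binaphthyl) quaternary ammonium bromide with 3,3'-bis(3,4,5-trifluorophenyl) groups (cat.), Cs2CO3 (solid), toluene, −20 °C
Reagents that add atoms: none
Why: asymmetric phase-transfer alkylation of an allene-1,3-dicarboxylate, in which deprotonation of the allenic C4–H gives a planar cumulenolate with enantiotopic faces at C4 and the chiral ammonium cation should allow the benzylic bromide to approach one face only, so that the (Ra) axis is set by catalyst control at the less hindered, hydrogen-bearing terminus.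

Step 11
Reactants: 16 1-tert-butyl 5-methyl (Ra)-2-(benzyloxy)-4-{[(3R)-3-hydroxy-2,2-dimethyl-3,4-dihydro-2H-chromen-6-yl]methyl}penta-2,3-dienedioate
Product: 17 (Ra)-2-(benzyloxy)-5-[(3R)-3-hydroxy-2,2-dimethyl-3,4-dihydro-2H-chromen-6-yl]-4-(methoxycarbonyl)penta-2,3-dienoic acid
Conditions: TFA/CH2Cl2 (1:4), anisole, 0 °C; aq. NaHCO3 wash, then pH 3
Reagents that add atoms: none
Why: acidolysis of the tert-butyl ester by loss of isobutene should spare the methyl ester, the benzyl enol ether and the allene, whose central carbon is the β-carbon of two acrylate units and therefore resists protonation, so the axis is not touched.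

Step 12
Reactants: 17 (Ra)-2-(benzyloxy)-5-[(3R)-3-hydroxy-2,2-dimethyl-3,4-dihydro-2H-chromen-6-yl]-4-(methoxycarbonyl)penta-2,3-dienoic acid; 18 1-(benzyloxy)-4-iodobenzene
Product: 20 methyl (2R)-4-(benzyloxy)-3-[4-(benzyloxy)phenyl]-2-{[(3R)-3-hydroxy-2,2-dimethyl-3,4-dihydro-2H-chromen-6-yl]methyl}-5-oxo-2,5-dihydrofuran-2-carboxylate, via aryl(butenolidyl)palladium intermediate 19 (not isolated)
Conditions: Pd(PPh3)4 (5 mol %), Ag2CO3 (10 mol %), i-Pr2NEt, MeCN, 70 °C
Reagents that add atoms: none
Why: Oxidative addition of 18 to zerovalent palladium and iodide abstraction by silver carbonate should give a cationic arylpalladium species (divalent palladium) that binds the C3=C4 π-bond of 17 on the face away from the carboxylate; the carboxylate oxygen then adds anti to the metal at allene C4, forming the O1–C5 lactone bond and intermediate 19, and C–C reductive elimination places the aryl group on the former central allene carbon (the β-carbon of both acrylate units, as in Heck regiochemistry). The closest known reaction type is the palladium/silver-cocatalysed coupling–cyclization of 2,3-allenoic acids with aryl halides, which is known to carry the axial chirality of optically active allenoic acids into C5 of the butenolide. Ring A closes in a 5-endo mode that is easy here because the attacked p-orbital of the distal allene π-bond lies in the plane of the forming ring. The only new stereocentre, quaternary C5, is set by axial-to-central chirality transfer: the carboxylate can bond to allene C4 only on the side of the C3=C4 bond on which it stands, so the (Ra) axis maps onto (R)-C5, provided that ring closure outruns any π-allyl isomerization. The step needs chemoselectivity for the carboxylate over the methyl ester, arylative over proton-terminated cyclization, and no β-hydride loss from the benzylic CH2. The free acid at C1 versus the ester on C4, excess aryl iodide with only catalytic silver, and the fast intramolecular C–O closure of the cationic pathway are expected to secure these.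

Step 13
Reactants: 20 methyl (2R)-4-(benzyloxy)-3-[4-(benzyloxy)phenyl]-2-{[(3R)-3-hydroxy-2,2-dimethyl-3,4-dihydro-2H-chromen-6-yl]methyl}-5-oxo-2,5-dihydrofuran-2-carboxylate
Product: 21 methyl (2R)-4-hydroxy-2-{[(3R)-3-hydroxy-2,2-dimethyl-3,4-dihydro-2H-chromen-6-yl]methyl}-3-(4-hydroxyphenyl)-5-oxo-2,5-dihydrofuran-2-carboxylate (CNP0275739.3)
Conditions: H2 (1 atm), Pd/C, EtOAc, rt
Reagents that add atoms: none
Why: hydrogenolysis of the aryl and enol benzyl ethers, under which the tetrasubstituted, electron-rich enol double bond of the butenolide, the methyl ester and both stereocentres are expected to survive.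

**Compound list**

1 | methyl 4-hydroxybenzoate | COC(=O)c1ccc(O)cc1 | starting material
2 | 3-chloro-3-methylbut-1-yne | CC(C)(Cl)C#C | starting material
3 | methyl 4-[(2-methylbut-3-yn-2-yl)oxy]benzoate | COC(=O)c1ccc(OC(C)(C)C#C)cc1 | intermediate
4 | methyl 4-hydroxy-3-(3-methylbuta-1,2-dien-1-yl)benzoate (ortho-allenylphenol, not isolated) | COC(=O)c1ccc(O)c(C=C=C(C)C)c1 | intermediate
5 | methyl 2,2-dimethyl-2H-chromene-6-carboxylate | COC(=O)c1ccc2OC(C)(C)C=Cc2c1 | intermediate
6 | methyl (3R,4R)-3,4-epoxy-2,2-dimethyl-3,4-dihydro-2H-chromene-6-carboxylate | COC(=O)c1ccc2c(c1)[C@@H]1[C@@H](O1)C(C)(C)O2 | intermediate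
7 | (3R)-6-(hydroxymethyl)-2,2-dimethyl-3,4-dihydro-2H-chromen-3-ol | OCc1ccc2c(c1)C[C@@H](O)C(C)(C)O2 | intermediate
8 | (3R)-6-(bromomethyl)-2,2-dimethyl-3,4-dihydro-2H-chromen-3-ol | BrCc1ccc2c(c1)C[C@@H](O)C(C)(C)O2 | intermediate
9 | di-tert-butyl L-tartrate | CC(C)(C)OC(=O)[C@H](O)[C@@H](O)C(=O)OC(C)(C)C | starting material
10 | tert-butyl glyoxylate | CC(C)(C)OC(=O)C=O | intermediate
11 | methyl propiolate | COC(=O)C#C | starting material
12 | methyl 3-lithiopropiolate (not isolated) | COC(=O)C#C[Li] | intermediate
13 | racemic 1-tert-butyl 5-methyl 2-hydroxypent-3-ynedioate | CC(C)(C)OC(=O)C(O)C#CC(=O)OC | intermediate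
14 | racemic 1-tert-butyl 5-methyl 2-(benzyloxy)pent-3-ynedioate | CC(C)(C)OC(=O)C(OCc1ccccc1)C#CC(=O)OC | intermediate
15 | racemic 1-tert-butyl 5-methyl 2-(benzyloxy)penta-2,3-dienedioate | CC(C)(C)OC(=O)C(OCc1ccccc1)=C=CC(=O)OC | intermediate
16 | 1-tert-butyl 5-methyl (Ra)-2-(benzyloxy)-4-{[(3R)-3-hydroxy-2,2-dimethyl-3,4-dihydro-2H-chromen-6-yl]methyl}penta-2,3-dienedioate | CC(C)(C)OC(=O)C(OCc1ccccc1)=[C@]=C(C(=O)OC)Cc1ccc2c(c1)C[C@@H](O)C(C)(C)O2 | intermediate
17 | (Ra)-2-(benzyloxy)-5-[(3R)-3-hydroxy-2,2-dimethyl-3,4-dihydro-2H-chromen-6-yl]-4-(methoxycarbonyl)penta-2,3-dienoic acid | OC(=O)C(OCc1ccccc1)=[C@]=C(C(=O)OC)Cc1ccc2c(c1)C[C@@H](O)C(C)(C)O2 | intermediate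
18 | 1-(benzyloxy)-4-iodobenzene | Ic1ccc(OCc2ccccc2)cc1 | starting material
19 | aryl(butenolidyl)palladium intermediate of step 12 (divalent palladium at C4 of the butenolide; phosphine ligands omitted; not isolated) | COC(=O)[C@]1(Cc2ccc3c(c2)C[C@@H](O)C(C)(C)O3)OC(=O)C(OCc2ccccc2)=C1[Pd]c1ccc(OCc2ccccc2)cc1 | intermediate
20 | methyl (2R)-4-(benzyloxy)-3-[4-(benzyloxy)phenyl]-2-{[(3R)-3-hydroxy-2,2-dimethyl-3,4-dihydro-2H-chromen-6-yl]methyl}-5-oxo-2,5-dihydrofuran-2-carboxylate | COC(=O)[C@]1(Cc2ccc3c(c2)C[C@@H](O)C(C)(C)O3)OC(=O)C(OCc2ccccc2)=C1c1ccc(OCc2ccccc2)cc1 | intermediate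
21 | methyl (2R)-4-hydroxy-2-{[(3R)-3-hydroxy-2,2-dimethyl-3,4-dihydro-2H-chromen-6-yl]methyl}-3-(4-hydroxyphenyl)-5-oxo-2,5-dihydrofuran-2-carboxylate | COC(=O)[C@]1(Cc2ccc3c(c2)C[C@@H](O)C(C)(C)O3)OC(=O)C(O)=C1c1ccc(O)cc1 | target

**Step count and risks**

Total step count: 13. Longest linear sequence: 9 steps (steps 1–5, then 10–13).

Steps most likely to fail:

Step 12. The axial information may be lost before ring closure (reversible carbopalladation and π-allyl isomerization). Silver may promote cyclization without aryl transfer, β-hydride loss from the benzylic CH2 may give a diene, or base may isomerize the allene. The fallback sets out from 17 and separates ring closure from arylation. Bromolactonization with CuBr2 (acetone/H2O, rt to 60 °C), a known halolactonization of 2,3-allenoic acids that closes the same O1–C5 bond with the same axial-to-central transfer, should give methyl (2S)-4-(benzyloxy)-3-bromo-2-{[(3R)-3-hydroxy-2,2-dimethyl-3,4-dihydro-2H-chromen-6-yl]methyl}-5-oxo-2,5-dihydrofuran-2-carboxylate F1. It has the same spatial arrangement at the quaternary carbon as 20; the descriptor changes only because bromine raises the priority of the ring carbon. Suzuki–Miyaura coupling of F1 with 4-(benzyloxy)phenylboronic acid (Pd(PPh3)4, K2CO3, toluene/EtOH/H2O, 80 °C) comes back to the route at 20.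

Step 10. Facial discrimination in the ion pair may be insufficient with a benzyloxy instead of an alkyl substituent on the allene. Alkylation may also compete at the benzyloxy-bearing terminus, or the product may isomerize to a diene under base. The fallback sets out from 15 and 8 and gives up catalyst control in favour of separation, which the fixed chroman stereocentre makes possible. Alkylation under achiral phase-transfer conditions (Bu4NBr, K2CO3, toluene, 0 °C) should give 1-tert-butyl 5-methyl 2-(benzyloxy)-4-{[(3R)-3-hydroxy-2,2-dimethyl-3,4-dihydro-2H-chromen-6-yl]methyl}penta-2,3-dienedioate as a mixture of both axis epimers F2. TFA/CH2Cl2 with anisole then gives 2-(benzyloxy)-5-[(3R)-3-hydroxy-2,2-dimethyl-3,4-dihydro-2H-chromen-6-yl]-4-(methoxycarbonyl)penta-2,3-dienoic acid as a mixture of both axis epimers F3. The two acids are diastereomers and would be separated by fractional crystallization of their (S)-1-phenylethylammonium salts or by preparative HPLC; the (Ra) epimer comes back to the route at 17.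

Step 11. Acid may cleave the benzyl enol ether or hydrate the alkoxyallene, or trigger proton-induced lactonization to a butenolide without the aryl group. The fallback sets out from 16 and avoids the free acid. Iodolactonization of the tert-butyl allenoate (I2, MeCN/H2O, rt), in which the ester carbonyl oxygen closes onto the iodine-activated allene and the tert-butyl group leaves as isobutene, should give methyl (2S)-4-(benzyloxy)-2-{[(3R)-3-hydroxy-2,2-dimethyl-3,4-dihydro-2H-chromen-6-yl]methyl}-3-iodo-5-oxo-2,5-dihydrofuran-2-carboxylate F4. Suzuki–Miyaura coupling of F4 with 4-(benzyloxy)phenylboronic acid (Pd(PPh3)4, K2CO3, toluene/EtOH/H2O, 80 °C) comes back to the route at 20, bypassing 17 and step 12.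

Further compounds
F1 | step 12 | methyl (2S)-4-(benzyloxy)-3-bromo-2-{[(3R)-3-hydroxy-2,2-dimethyl-3,4-dihydro-2H-chromen-6-yl]methyl}-5-oxo-2,5-dihydrofuran-2-carboxylate | COC(=O)[C@]1(Cc2ccc3c(c2)C[C@@H](O)C(C)(C)O3)OC(=O)C(OCc2ccccc2)=C1Br
F2 | step 10 | 1-tert-butyl 5-methyl 2-(benzyloxy)-4-{[(3R)-3-hydroxy-2,2-dimethyl-3,4-dihydro-2H-chromen-6-yl]methyl}penta-2,3-dienedioate, mixture of both axis epimers | CC(C)(C)OC(=O)C(OCc1ccccc1)=C=C(C(=O)OC)Cc1ccc2c(c1)C[C@@H](O)C(C)(C)O2
F3 | step 10 | 2-(benzyloxy)-5-[(3R)-3-hydroxy-2,2-dimethyl-3,4-dihydro-2H-chromen-6-yl]-4-(methoxycarbonyl)penta-2,3-dienoic acid, mixture of both axis epimers | OC(=O)C(OCc1ccccc1)=C=C(C(=O)OC)Cc1ccc2c(c1)C[C@@H](O)C(C)(C)O2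
F4 | step 11 | methyl (2S)-4-(benzyloxy)-2-{[(3R)-3-hydroxy-2,2-dimethyl-3,4-dihydro-2H-chromen-6-yl]methyl}-3-iodo-5-oxo-2,5-dihydrofuran-2-carboxylate | COC(=O)[C@]1(Cc2ccc3c(c2)C[C@@H](O)C(C)(C)O3)OC(=O)C(OCc2ccccc2)=C1I
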